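**Assumption (one line):** (Z)-nerylacetone is available as the pure Z isomer (otherwise it is two steps from nerol), and the macrocyclic NHK is assumed to favour the (7S) carbinol by substrate control.

## Retrosynthetic overview
1. The target comes from diacetylation of 21. The tetrahydrofuran forms by 5-exo opening of a trans-epoxide (Shi epoxidation of an E-alkene) by the C7 allylic alcohol.
2. C7 and the 14-membered carbocycle come from an intramolecular Nozaki–Hiyama–Kishi (NHK) reaction of a vinyl iodide with a C7 aldehyde.
3. The ε-lactone with C11/C12 comes from 7-exo opening of a cis-epoxide (Shi epoxidation of a Z-alkene) by a tethered 2-substituted acrylic acid. This is the proposed new step.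
4. C1 comes from an organocatalytic enal–malonate Michael addition, followed by decarboxylative methylenation. The E-alkene C3=C4 comes from cross-metathesis.
5. The skeleton comes from nerylacetone, a CH–CHO homologation and 4-methylpent-4-en-1-ol. Ring order: lactone (Step 11), then macrocycle (Step 16), then THF (Step 17).

## Route

**Step 1**
Reactants: 1 (Z)-nerylacetone
Product: 2 vinyl triflate (terminal enol triflate)
Conditions: LDA, THF, −78 °C; then PhNTf2, −78 → 0 °C
Reagents that add atoms: PhNTf2, O=S(=O)(N(c1ccccc1)S(=O)(=O)C(F)(F)F)C(F)(F)F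
Why: Kinetic deprotonation of the methyl ketone at CH3, then O-triflation of the enolate (enol triflate formation).

**Step 2**
Reactants: 2
Product: 3 (Z)-2-iodo-6,10-dimethylundeca-1,5,9-triene
Conditions: NaI, Ni(cod)2 (10 mol %)/dtbbpy, DMA/THF, 23 °C
Reagents that add atoms: NaI, [Na+].[I-]
Why: Ni-catalysed triflate-to-iodide exchange gives the vinyl iodide needed for NHK coupling without touching the trisubstituted alkenes.

**Step 3**
Reactants: 3
Product: 4 racemic 3-[(3Z)-7-iodo-3-methylocta-3,7-dien-1-yl]-2,2-dimethyloxirane
Conditions: NBS, THF/H2O, 0 °C; then K2CO3, MeOH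
Reagents that add atoms: water, O (the O of the epoxide)
Why: Bromohydrin formation is selective for the gem-dimethyl terminal alkene, and base then closes the epoxide (Halohydrin/epoxide formation). The epoxide is destroyed in Step 4, so no stereochemistry is needed here.

**Step 4**
Reactants: 4
Product: 5 (4Z)-8-iodo-4-methylnona-4,8-dienal
Conditions: H5IO6, THF/Et2O, 0 °C
Reagents that add atoms: none
Why: Periodic acid cleaves the epoxide oxidatively to the aldehyde and acetone, which unmasks C1 as CHO.

**Step 5**
Reactants: 5; 6 (triphenylphosphoranylidene)acetaldehyde, O=CC=P(c1ccccc1)(c1ccccc1)c1ccccc1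
Product: 7 (2E,6Z)-10-iodo-6-methylundeca-2,6,10-trienal
Conditions: toluene, 80 °C
Reagents that add atoms: none beyond reactant 6
Why: Stabilised-ylide Wittig olefination gives the E-enal (C3 as CHO, C2=C1), the Michael acceptor for Step 6.

**Step 6**
Reactants: 7; 8 tert-butyl methyl malonate, COC(=O)CC(=O)OC(C)(C)C
Product: 9 OHC–CH2–C1H[(Z)-CH2CH2C(Me)=CHCH2CH2C(I)=CH2]–CH(CO2Me)(CO2tBu), C1 (R)
Conditions: (S)-diphenylprolinol TMS ether (10 mol %; use the enantiomer that gives 1R), PhCO2H (10 mol %), toluene, rt
Reagents that add atoms: none beyond reactant 8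
Why: Iminium-ion organocatalytic conjugate addition (Jørgensen–Hayashi) sets C1 by facial shielding of the enal; the malonate C15 epimers are irrelevant because that carbon becomes sp2 later.

**Step 7**
Reactants: 9
Product: 10 vinyl compound, C3H=CH2 in place of CHO (C1 R)
Conditions: Zn, CH2Br2, TiCl4, THF/CH2Cl2, 0 °C → rt
Reagents that add atoms: CH2Br2, BrCBr
Why: Lombardo–Takai methylenation is non-basic, so it avoids retro-Michael loss of the C1 stereocentre of the β-malonyl aldehyde.

**Step 8**
Reactants: 10
Product: 11 malonic acid tert-butyl half-ester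
Conditions: LiOH·H2O (1.0 equiv), THF/H2O, 0 °C
Reagents that add atoms: LiOH, [Li+].[OH-]
Why: Selective saponification of the methyl ester, with the hindered tert-butyl ester untouched.

**Step 9**
Reactants: 11
Product: 12 tert-butyl 2-substituted acrylate (C15=C16 installed)
Conditions: (CH2O)n, Et2NH, EtOAc, 70 °C
Reagents that add atoms: formaldehyde, C=O
Why: Decarboxylative Mannich/Knoevenagel-type methylenation of the malonic half-ester gives the 2-substituted acrylate; C1 is untouched.

**Step 10**
Reactants: 12
Product: 13 cis-epoxide (11R,12S) of the Z-trisubstituted C11=C12 alkene (C1 R)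
Conditions: Shi oxazolidinone ketone catalyst (30 mol %; enantiomer giving 11R,12S), Oxone, K2CO3/AcOH buffer, Bu4NHSO4, MeCN/DMM/H2O, 0 °C
Reagents that add atoms: Oxone, OOS(=O)(=O)[O-].[K+]
Why: Shi asymmetric epoxidation through a chiral dioxirane sets C11 and C12 by catalyst control; the Z geometry gives the cis-epoxide needed after inversion at C12. The terminal vinyl, vinyl iodide and acrylate are unreactive.

**Step 11**
Reactants: 13
Product: 14 ε-lactone 14, (1R,11R,12R) with C11-OH, α-methylene, vinyl and vinyl iodide intact
Conditions: TFA (10 equiv), CH2Cl2 (0.005 M), 0 °C → rt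
Reagents that add atoms: none
Why: Proposed new method: TFA cleaves the tert-butyl ester, and the freed acrylic acid attacks the protonated cis-epoxide at the tertiary carbon C12 by 7-exo backside attack. This gives inversion to 12R with C11 retained (R) and the epoxide oxygen becoming the C11 hydroxyl. The closest known reaction is acid-promoted epoxy-acid lactonization (5-exo and 6-exo), here extended to a seven-membered closure at a tertiary carbon; high dilution disfavours intermolecular trifluoroacetolysis.

**Step 12**
Reactants: 14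
Product: 15 C11 acetate
Conditions: Ac2O, DMAP, pyridine, CH2Cl2, rt
Reagents that add atoms: Ac2O, CC(=O)OC(C)=O
Why: Routine acylation of the secondary alcohol installs the C11 acetate; no stereocentre is affected.

**Step 13**
Reactants: 15; 16 4-methylpent-4-en-1-ol, CC(=C)CCCO
Product: 17 (E)-trisubstituted alkene C3=C4 with terminal C7H2OH (C5–C7 chain)
Conditions: Hoveyda–Grubbs II (5 mol %), CH2Cl2, 40 °C, 5 equiv of 16
Reagents that add atoms: none beyond reactant 16
Why: Cross-metathesis of a monosubstituted alkene with a 1,1-disubstituted alkene gives the thermodynamic E-trisubstituted alkene; the Z-trisubstituted alkene and vinyl iodide are inert.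

**Step 14**
Reactants: 17
Product: 18 trans-epoxide (3S,4S)
Conditions: Shi fructose-derived ketone (30 mol %; enantiomer giving 3S,4S), Oxone, K2CO3 buffer (pH ~9.5), MeCN/DMM, 0 °C
Reagents that add atoms: Oxone, OOS(=O)(=O)[O-].[K+]
Why: Shi epoxidation of the E-trisubstituted alkene gives the trans-epoxide, setting C3 and C4; the electron-poor acrylate does not react.

**Step 15**
Reactants: 18
Product: 19 C7 aldehyde
Conditions: Dess–Martin periodinane, NaHCO3, CH2Cl2, 0 °C → rt
Reagents that add atoms: none
Why: Buffered oxidation of the primary alcohol leaves the epoxide, acetate and vinyl iodide intact.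

**Step 16**
Reactants: 19
Product: 20 macrocyclic epoxy alcohol (7S assumed)
Conditions: CrCl2 (8 equiv), NiCl2 (0.5 mol %), DMF, rt, syringe-pump addition (0.002 M)
Reagents that add atoms: none
Why: Intramolecular Nozaki–Hiyama–Kishi coupling of the vinyl iodide with the aldehyde closes the 14-membered ring, forms the C7–C8 bond and the exocyclic methylene, and sets C7 by macrocyclic conformational control.

**Step 17**
Reactants: 20
Product: 21 THF with free C3-OH
Conditions: CSA (10 mol %), CH2Cl2, 0 °C
Reagents that add atoms: none
Why: Acid-catalysed 5-exo opening of the trans-epoxide at tertiary C4 by the C7-OH proceeds with inversion at C4 (4S-epoxide gives 4R), retains C3 (S) and gives the cis-2,5-THF.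

**Step 18**
Reactants: 21
Product: 22 granosolide B
Conditions: Ac2O, DMAP, Et3N, CH2Cl2, rt
Reagents that add atoms: Ac2O, CC(=O)OC(C)=O
Why: Acetylation of the C3 alcohol gives the target; no stereocentre is touched.

## Compound list
1 | (Z)-nerylacetone | CC(=O)CC/C=C(/C)CCC=C(C)C | starting material
2 | vinyl triflate | C=C(OS(=O)(=O)C(F)(F)F)CC/C=C(/C)CCC=C(C)C | intermediate
3 | vinyl iodide | C=C(I)CC/C=C(/C)CCC=C(C)C | intermediate
4 | terminal epoxide (racemic) | C=C(I)CC/C=C(/C)CCC1OC1(C)C | intermediate
5 | (4Z)-8-iodo-4-methylnona-4,8-dienal | C=C(I)CC/C=C(/C)CCC=O | intermediate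
6 | (triphenylphosphoranylidene)acetaldehyde | O=CC=P(c1ccccc1)(c1ccccc1)c1ccccc1 | starting material
7 | (2E,6Z)-enal | C=C(I)CC/C=C(/C)CC/C=C/C=O | intermediate
8 | tert-butyl methyl malonate | COC(=O)CC(=O)OC(C)(C)C | starting material
9 | Michael adduct (1R) | O=CC[C@@H](CC/C(C)=C\CCC(I)=C)C(C(=O)OC)C(=O)OC(C)(C)C | intermediate
10 | vinyl malonate | C=CC[C@@H](CC/C(C)=C\CCC(I)=C)C(C(=O)OC)C(=O)OC(C)(C)C | intermediate
11 | half-acid | C=CC[C@@H](CC/C(C)=C\CCC(I)=C)C(C(=O)O)C(=O)OC(C)(C)C | intermediate
12 | tert-butyl acrylate | C=CC[C@@H](CC/C(C)=C\CCC(I)=C)C(=C)C(=O)OC(C)(C)C | intermediate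
13 | cis-epoxide (11R,12S) | C=CC[C@@H](CC[C@]1(C)O[C@@H]1CCC(I)=C)C(=C)C(=O)OC(C)(C)C | intermediate
14 | hydroxy lactone | C=CC[C@H]1CC[C@](C)([C@H](O)CCC(I)=C)OC(=O)C1=C | intermediate
15 | acetoxy lactone | C=CC[C@H]1CC[C@](C)([C@H](OC(C)=O)CCC(I)=C)OC(=O)C1=C | intermediate
16 | 4-methylpent-4-en-1-ol | CC(=C)CCCO | starting material
17 | E-alkenol (CM product) | OCCC/C(C)=C/C[C@H]1CC[C@](C)([C@H](OC(C)=O)CCC(I)=C)OC(=O)C1=C | intermediate
18 | trans-epoxy alcohol (3S,4S) | OCCC[C@]1(C)O[C@H]1C[C@H]2CC[C@](C)([C@H](OC(C)=O)CCC(I)=C)OC(=O)C2=C | intermediate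
19 | epoxy aldehyde | O=CCC[C@]1(C)O[C@H]1C[C@H]2CC[C@](C)([C@H](OC(C)=O)CCC(I)=C)OC(=O)C2=C | intermediate
20 | macrocyclic epoxy alcohol | C=C1C(=O)O[C@]2(C)CC[C@@H]1C[C@@H]3O[C@@]3(C)CC[C@H](O)C(=C)CC[C@H]2OC(C)=O | intermediate
21 | THF hydroxy lactone (3-OH) | C=C1C(=O)O[C@]2(C)CC[C@@H]1C[C@H](O)[C@@]1(C)CC[C@H](O1)C(=C)CC[C@H]2OC(C)=O | intermediate
22 | granosolide B | C=C1C(=O)O[C@]2(C)CC[C@@H]1C[C@H](OC(C)=O)[C@@]1(C)CC[C@H](O1)C(=C)CC[C@H]2OC(C)=O | target

## Totals
Total step count: 18. Longest linear sequence: 18 (from 1).

## Three steps most likely to fail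
1. **Step 11 (proposed new lactonization).** The 7-exo closure at a tertiary carbon may lose to intermolecular trifluoroacetolysis, E1 elimination or Meinwald rearrangement. Fallback: hydrolyse epoxide 13 with aqueous HClO4/THF (inversion at C12) to the (11R,12R)-diol, acetylate C11, remove the tert-butyl ester with TFA, and close the lactone by Yamaguchi lactonization on the tertiary C12-OH.
2. **Step 16 (macrocyclic NHK).** Cr(II) may attack the α-methylene lactone, or C7 may form as the wrong epimer, which would give the trans-THF. Fallback: use Krapcho decarboxylation instead of the Step 9 methylenation, run the NHK on the saturated lactone, and install the methylene last (Eschenmoser's salt, then MeI/DBU) before Step 18. If the C7 epimer is the problem, oxidise the alcohol to the enone and reduce it with (R)-CBS.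
3. **Step 10 (Shi epoxidation of the Z-alkene).** Cis-type trisubstituted alkenes often give only moderate ee. Fallback: use the E-alkene series from trans-geranylacetone and set the same (11R,12R)-diol by Sharpless asymmetric dihydroxylation (OsO4/(DHQD)2PHAL), then close the lactone as in fallback 1.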